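**Retrosynthetic overview**
1. Target ⇐ deprotection and allylic oxidation ⇐ substrate-controlled MeLi addition (sets C4) to a 4-hydroxycyclohex-2-enone closed by ring-closing metathesis.
2. Metathesis substrate ⇐ vinyl Grignard opening of an α,α-disubstituted γ-vinyl-γ-butyrolactone; quaternary C5 ⇐ enolate alkylation, trans to the β-ethyl group, with the complete C1′–C12′ side-chain iodide.
3. Lactone core ⇐ Ireland–Claisen [3,3] rearrangement of (S,Z)-hex-3-en-2-yl propanoate (forms C5–C6, sets C6 by chirality transfer), then selenolactonisation.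
4. Side chain ⇐ C5′ dithiane + C1′–C4′ epoxide (from (S)-3-hydroxy-γ-butyrolactone), then 1,3-syn reduction; C6′ and C9′ ⇐ SN2 coupling of (R)-citronellyl Grignard with (R)-lactate triflate.
5. Ring order: the temporary γ-lactone first, the cyclohexenone last.

Locants: side chain C1′ (CH2OH) to C12′ (CH2 on the ring); ring C1 (C=O), C2=C3, C4 (C–OH), C5 (quaternary), C6 (CH–Et). Assumption: (S)-3-hydroxy-γ-butyrolactone, methyl (R)-lactate, (R)-citronellyl bromide and (S)-but-3-yn-2-ol are bought enantiopure.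

**Route**

Step 1
Reactants: 1 (S)-3-hydroxy-γ-butyrolactone
Product: 3 (3S,4S)-3-ethyl-4-hydroxyoxolan-2-one, via dilithium dianion 2 (not isolated)
Conditions: LiN(i-Pr)2 (2.2 equiv), THF, −78 °C; EtI, DMPU, −78 to −40 °C; H2O
Reagents that add atoms: iodoethane, CCI
Why: Dianion alkylation of a β-hydroxy lactone (Fráter–Seebach type) brings the electrophile in anti to the neighbouring OLi group, giving the trans lactone whose two centres become C2′ and C3′.

Step 2
Reactants: 3 (3S,4S)-3-ethyl-4-hydroxyoxolan-2-one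
Product: 4 (2R,3S)-2-ethylbutane-1,3,4-triol
Conditions: LiAlH4, THF, 0 to 65 °C; H2O then 15% aq. NaOH
Reagents that add atoms: none
Why: Hydride reduction of the lactone gives the triol and touches neither stereocentre.

Step 3
Reactants: 4 (2R,3S)-2-ethylbutane-1,3,4-triol
Product: 5 (2R)-2-[(4S)-2,2-dimethyl-1,3-dioxolan-4-yl]butan-1-ol
Conditions: Me2C(OMe)2, acetone, TsOH (cat.), 25 °C
Reagents that add atoms: 2,2-dimethoxypropane, COC(C)(C)OC
Why: Thermodynamic acetalisation prefers the five-membered dioxolane of the terminal 1,2-diol over the 1,3-dioxane, so only the C1′ hydroxyl stays free.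

Step 4
Reactants: 5 (2R)-2-[(4S)-2,2-dimethyl-1,3-dioxolan-4-yl]butan-1-ol
Product: 6 tert-butyl{(2R)-2-[(4S)-2,2-dimethyl-1,3-dioxolan-4-yl]butoxy}diphenylsilane
Conditions: t-BuPh2SiCl, imidazole, DMF, 25 °C
Reagents that add atoms: tert-butyl(chloro)diphenylsilane, CC(C)(C)[Si](Cl)(c1ccccc1)c1ccccc1
Why: Silylation of the only free (primary) alcohol gives an ether that survives the acid, base and organometallic steps ahead.

Step 5
Reactants: 6 tert-butyl{(2R)-2-[(4S)-2,2-dimethyl-1,3-dioxolan-4-yl]butoxy}diphenylsilane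
Product: 7 (2S,3R)-3-({[tert-butyl(diphenyl)silyl]oxy}methyl)pentane-1,2-diol
Conditions: AcOH/H2O 4:1, 40 °C
Reagents that add atoms: none
Why: Acid-catalysed acetal hydrolysis frees the 1,2-diol while the TBDPS ether is stable.

Step 6
Reactants: 7 (2S,3R)-3-({[tert-butyl(diphenyl)silyl]oxy}methyl)pentane-1,2-diol
Product: 9 tert-butyl{(2R)-2-[(2S)-oxiran-2-yl]butoxy}diphenylsilane, via primary tosylate 8 (not isolated)
Conditions: NaH (2.2 equiv), 1-(p-tolylsulfonyl)imidazole, THF, 0 to 25 °C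
Reagents that add atoms: none
Why: Selective sulfonylation of the primary hydroxyl and intramolecular Williamson closure by the secondary alkoxide give the terminal epoxide with the C3′–O bond untouched.

Step 7
Reactants: 10 methyl (R)-lactate
Product: 11 methyl (2R)-2-{[(trifluoromethyl)sulfonyl]oxy}propanoate
Conditions: Tf2O, 2,6-lutidine, CH2Cl2, −78 to 0 °C
Reagents that add atoms: trifluoromethanesulfonic anhydride, O=S(=O)(OS(=O)(=O)C(F)(F)F)C(F)(F)F
Why: O-sulfonylation makes the lactate hydroxyl a leaving group without touching the stereocentre.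

Step 8
Reactants: 11 methyl (2R)-2-{[(trifluoromethyl)sulfonyl]oxy}propanoate; 12 (R)-citronellyl bromide
Product: 14 methyl (2R,5R)-2,5,9-trimethyldec-8-enoate, via Grignard reagent 13 (not isolated)
Conditions: 12, Mg, THF, 40 °C; then added to 11, ZnCl2 (5 mol %), THF, 0 °C
Reagents that add atoms: none
Why: Zinc-catalysed SN2 alkylation of the α-triflyloxy ester by the Grignard reagent goes with clean inversion, so the R lactate centre becomes 6′R while 9′R comes unchanged from citronellyl bromide.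

Step 9
Reactants: 14 methyl (2R,5R)-2,5,9-trimethyldec-8-enoate
Product: 15 (2R,5R)-2,5,9-trimethyldec-8-enal
Conditions: i-Bu2AlH (1.05 equiv), CH2Cl2, −78 °C; aq. potassium sodium tartrate
Reagents that add atoms: none
Why: Partial ester reduction stops at the aluminium hemiacetal at −78 °C and gives the α-methyl aldehyde without epimerisation.

Step 10
Reactants: 15 (2R,5R)-2,5,9-trimethyldec-8-enal
Product: 16 2-[(2R,5R)-5,9-dimethyldec-8-en-2-yl]-1,3-dithiane
Conditions: HS(CH2)3SH, BF3·OEt2 (cat.), CH2Cl2, −20 °C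
Reagents that add atoms: propane-1,3-dithiol, SCCCS
Why: Lewis-acid thioacetalisation gives the dithiane (an acyl-anion equivalent) faster than the α-centre can enolise.

Step 11
Reactants: 16 2-[(2R,5R)-5,9-dimethyldec-8-en-2-yl]-1,3-dithiane; 9 tert-butyl{(2R)-2-[(2S)-oxiran-2-yl]butoxy}diphenylsilane
Product: 18 (2R,3R)-3-({[tert-butyl(diphenyl)silyl]oxy}methyl)-1-{2-[(2R,5R)-5,9-dimethyldec-8-en-2-yl]-1,3-dithian-2-yl}pentan-2-ol, via 2-lithiodithiane 17 (not isolated)
Conditions: t-BuLi, THF/HMPA 10:1, −78 °C; then 9, −78 to −30 °C; H2O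
Reagents that add atoms: none
Why: Corey–Seebach umpolung, in which the lithiated dithiane opens the terminal epoxide at CH2 (SN2), forms C4′–C5′ and releases the C3′ alcohol with its configuration intact.

Step 12
Reactants: 18 hydroxy dithiane
Product: 19 (3R,4R,7R,10R)-3-({[tert-butyl(diphenyl)silyl]oxy}methyl)-4-hydroxy-7,10,14-trimethylpentadec-13-en-6-one
Conditions: MeI, CaCO3, MeCN/H2O 9:1, 45 °C
Reagents that add atoms: water, O
Why: Alkylative dithiane hydrolysis (S-methylation, then hydrolysis) unveils the C5′ ketone under near-neutral conditions that spare the alkene, the silyl ether and the α-methyl centre.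

Step 13
Reactants: 19 β-hydroxy ketone
Product: 21 (3R,4R,6S,7R,10R)-3-({[tert-butyl(diphenyl)silyl]oxy}methyl)-7,10,14-trimethylpentadec-13-ene-4,6-diol, via boron chelate 20 (not isolated)
Conditions: Et2BOMe, THF/MeOH 4:1, −78 °C; NaBH4; then MeOH co-evaporation
Reagents that add atoms: none
Why: Narasaka–Prasad reduction, in which external hydride attacks the six-membered boron chelate axially, gives the 1,3-syn diol (5′S) under control of C3′.

Step 14
Reactants: 21 syn-1,3-diol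
Product: 22 tert-butyl{(2R)-2-[(4R,6S)-6-[(2R,5R)-5,9-dimethyldec-8-en-2-yl]-2,2-dimethyl-1,3-dioxan-4-yl]butoxy}diphenylsilane
Conditions: Me2C(OMe)2, PPTS (cat.), CH2Cl2, 25 °C
Reagents that add atoms: 2,2-dimethoxypropane, COC(C)(C)OC
Why: Acetalisation of the syn-1,3-diol gives the chair acetonide that protects both alcohols.

Step 15
Reactants: 22 acetonide alkene
Product: 24 (4S,7R)-7-[(4S,6R)-6-{(2R)-1-[tert-butyl(diphenyl)silyl]oxybutan-2-yl}-2,2-dimethyl-1,3-dioxan-4-yl]-4-methyloctan-1-ol, via aldehyde 23 (not isolated)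
Conditions: O3, CH2Cl2/MeOH 4:1, −78 °C; then NaBH4, −78 to 0 °C
Reagents that add atoms: ozone, [O-][O+]=O
Why: Ozonolysis of the only alkene with reductive work-up removes the isopropylidene end and leaves C12′ as a primary alcohol.

Step 16
Reactants: 24 primary alcohol
Product: 25 tert-butyl{(2R)-2-[(4R,6S)-6-[(2R,5S)-8-iodo-5-methyloctan-2-yl]-2,2-dimethyl-1,3-dioxan-4-yl]butoxy}diphenylsilane
Conditions: I2, PPh3, imidazole, CH2Cl2, 0 °C
Reagents that add atoms: iodine, II
Why: Appel-type iodination converts the primary alcohol into the iodide under buffered conditions that keep the acetonide.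

Step 17
Reactants: 26 (S)-but-3-yn-2-ol
Product: 28 (S)-hex-3-yn-2-ol, via dilithio acetylide 27 (not isolated)
Conditions: n-BuLi (2.1 equiv), THF, −78 to 0 °C; EtI, DMPU, 0 to 25 °C; H2O
Reagents that add atoms: iodoethane, CCI
Why: Alkylation of the alkoxide–acetylide dianion takes place at the more nucleophilic acetylide carbon and leaves the carbinol centre untouched.

Step 18
Reactants: 28 (S)-hex-3-yn-2-ol
Product: 29 (2S,3Z)-hex-3-en-2-ol
Conditions: H2 (1 atm), Pd/CaCO3 poisoned with Pb(OAc)2, quinoline, hexane, 25 °C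
Reagents that add atoms: none
Why: Lindlar semi-hydrogenation adds H2 syn and stops at the Z-alkene that locks the transition state of step 20.

Step 19
Reactants: 29 (2S,3Z)-hex-3-en-2-ol
Product: 30 (2S,3Z)-hex-3-en-2-yl propanoate
Conditions: EtCOCl, pyridine, DMAP (cat.), CH2Cl2, 0 °C
Reagents that add atoms: propanoyl chloride, CCC(Cl)=O
Why: Simple O-acylation supplies the ester needed for the enolate rearrangement.

Step 20
Reactants: 30 (2S,3Z)-hex-3-en-2-yl propanoate
Product: 33 (2R,3S,4E)-3-ethyl-2-methylhex-4-enoic acid, via silyl ketene acetal 31 (not isolated), via trimethylsilyl ester 32 (not isolated)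
Conditions: LiN(i-Pr)2, THF, −78 °C; Me3SiCl; −78 to 60 °C; then H2O
Reagents that add atoms: none
Why: Ireland–Claisen [3,3]-sigmatropic rearrangement, with the carbinol methyl held pseudo-equatorial by allylic strain against the Z-ethyl group, forms the C5–C6 bond on one face only and transfers the S carbinol configuration to C6 (the C5 centre formed here is planarised again in step 22).

Step 21
Reactants: 33 (2R,3S,4E)-3-ethyl-2-methylhex-4-enoic acid
Product: 36 (3R,4R,5S)-5-ethenyl-4-ethyl-3-methyloxolan-2-one, via selenolactone 34 (not isolated), via selenoxide 35 (not isolated)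
Conditions: PhSeCl, pyridine, CH2Cl2, −78 to 25 °C; then 30% H2O2, THF, 0 to 25 °C
Reagents that add atoms: none
Why: Phenylselenolactonisation (5-exo, anti addition) and selenoxide syn-elimination away from the ring oxygen place the lactone oxygen on C1 next to a terminal vinyl group; the C1 configuration (mainly trans to ethyl) does not matter because C1 becomes the ketone in step 26.

Step 22
Reactants: 36 (3R,4R,5S)-5-ethenyl-4-ethyl-3-methyloxolan-2-one; 25 side-chain iodide
Product: 38 (3R,4R,5S)-lactone bearing the protected C1′–C12′ chain at C3 (2′R,3′R,5′S,6′R,9′R), via lithium enolate 37 (not isolated)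
Conditions: 36 (2 equiv), LiN(i-Pr)2, THF, −78 °C; then 25, HMPA, −78 to −20 °C
Reagents that add atoms: none
Why: In this lactone enolate alkylation the iodide approaches the planar enolate anti to the adjacent β-ethyl group, so the chain ends up trans to ethyl and the methyl cis (C5 R), as the target requires.

Step 23
Reactants: 38 alkylated lactone
Product: 40 γ-hydroxy divinyl ketone (C4 vinyl ketone and C1 allylic alcohol; C1 S C5 R C6 R), via lactol 39 (not isolated)
Conditions: CH2=CHMgBr (1.5 equiv), THF, −78 to −30 °C; H2O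
Reagents that add atoms: vinylmagnesium bromide, C=C[Mg]Br
Why: Single Grignard addition to the lactone carbonyl gives a magnesium lactolate that resists a second addition and opens on work-up to the γ-hydroxy vinyl ketone, the ring–chain tautomer of the lactol.

Step 24
Reactants: 40 γ-hydroxy divinyl ketone
Product: 41 4-hydroxycyclohex-2-enone with C4 as ketone and C1 as carbinol (C1 S C5 R C6 R)
Conditions: second-generation Hoveyda–Grubbs catalyst (5 mol %), CH2Cl2 (5 mM), 40 °C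
Reagents that add atoms: none
Why: Ring-closing metathesis between the vinyl ketone and the allylic alcohol closes the six-membered enone and expels ethene.

Step 25
Reactants: 41 hydroxy enone
Product: 42 cyclohex-2-ene-1,4-diol with the tertiary C4 carbinol (C1 S C4 R C5 R C6 R)
Conditions: MeLi (3 equiv), THF, −78 °C; H2O
Reagents that add atoms: methyllithium, [Li]C
Why: In this 1,2-addition to a non-enolisable enone carbonyl under cyclic substrate control, the face syn to C6–Et is screened in either half-chair by an axial C5–CH3 or C6–C2H5, so methyl arrives from the C6–H face and the new hydroxyl is cis to C5–CH3 and C6–Et (4R).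

Step 26
Reactants: 42 diol
Product: 43 protected target (1′-OTBDPS and 3′,5′-acetonide; ring 4R,5R,6R)
Conditions: MnO2 (20 equiv), CH2Cl2, 25 °C
Reagents that add atoms: none
Why: MnO2 oxidises only the secondary allylic alcohol to the enone, since the tertiary allylic alcohol has no carbinol hydrogen.

Step 27
Reactants: 43 protected target
Product: 44 CNP0104178.2
Conditions: 48% aq. HF, MeCN, 0 to 25 °C
Reagents that add atoms: none
Why: Acidic fluoride cleaves the TBDPS ether and hydrolyses the acetonide in one operation without base, so the epimerisable C6 centre is left alone.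

**Compound list**

1 | (S)-3-hydroxy-γ-butyrolactone [(4S)-4-hydroxyoxolan-2-one] | O=C1C[C@H](O)CO1 | starting material
2 | dilithium dianion of 1 | [Li]OC1=C[C@H](O[Li])CO1 | intermediate
3 | (3S,4S)-3-ethyl-4-hydroxyoxolan-2-one | O=C1[C@@H](CC)[C@H](O)CO1 | intermediate
4 | (2R,3S)-2-ethylbutane-1,3,4-triol | CC[C@H](CO)[C@H](O)CO | intermediate
5 | (2R)-2-[(4S)-2,2-dimethyl-1,3-dioxolan-4-yl]butan-1-ol | CC[C@H](CO)[C@H]1COC(C)(C)O1 | intermediate
6 | tert-butyl{(2R)-2-[(4S)-2,2-dimethyl-1,3-dioxolan-4-yl]butoxy}diphenylsilane | CC[C@H](CO[Si](c1ccccc1)(c1ccccc1)C(C)(C)C)[C@H]1COC(C)(C)O1 | intermediate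
7 | (2S,3R)-3-({[tert-butyl(diphenyl)silyl]oxy}methyl)pentane-1,2-diol | CC[C@H](CO[Si](c1ccccc1)(c1ccccc1)C(C)(C)C)[C@H](O)CO | intermediate
8 | primary 4-methylbenzenesulfonate of 7 | CC[C@H](CO[Si](c1ccccc1)(c1ccccc1)C(C)(C)C)[C@H](O)COS(=O)(=O)c1ccc(C)cc1 | intermediate
9 | tert-butyl{(2R)-2-[(2S)-oxiran-2-yl]butoxy}diphenylsilane | CC[C@H](CO[Si](c1ccccc1)(c1ccccc1)C(C)(C)C)[C@H]1CO1 | intermediate
10 | methyl (R)-lactate | C[C@@H](O)C(=O)OC | starting material
11 | methyl (2R)-2-{[(trifluoromethyl)sulfonyl]oxy}propanoate | C[C@@H](OS(=O)(=O)C(F)(F)F)C(=O)OC | intermediate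
12 | (R)-citronellyl bromide [(6R)-8-bromo-2,6-dimethyloct-2-ene] | BrCC[C@H](C)CCC=C(C)C | starting material
13 | (R)-citronellylmagnesium bromide | Br[Mg]CC[C@H](C)CCC=C(C)C | intermediate
14 | methyl (2R,5R)-2,5,9-trimethyldec-8-enoate | COC(=O)[C@H](C)CC[C@H](C)CCC=C(C)C | intermediate
15 | (2R,5R)-2,5,9-trimethyldec-8-enal | O=C[C@H](C)CC[C@H](C)CCC=C(C)C | intermediate
16 | 2-[(2R,5R)-5,9-dimethyldec-8-en-2-yl]-1,3-dithiane | C1CSC(SC1)[C@H](C)CC[C@H](C)CCC=C(C)C | intermediate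
17 | 2-lithio derivative of 16 | [Li]C1(SCCCS1)[C@H](C)CC[C@H](C)CCC=C(C)C | intermediate
18 | (2R,3R)-3-({[tert-butyl(diphenyl)silyl]oxy}methyl)-1-{2-[(2R,5R)-5,9-dimethyldec-8-en-2-yl]-1,3-dithian-2-yl}pentan-2-ol | CC[C@H](CO[Si](c1ccccc1)(c1ccccc1)C(C)(C)C)[C@H](O)CC1(SCCCS1)[C@H](C)CC[C@H](C)CCC=C(C)C | intermediate
19 | (3R,4R,7R,10R)-3-({[tert-butyl(diphenyl)silyl]oxy}methyl)-4-hydroxy-7,10,14-trimethylpentadec-13-en-6-one | CC[C@H](CO[Si](c1ccccc1)(c1ccccc1)C(C)(C)C)[C@H](O)CC(=O)[C@H](C)CC[C@H](C)CCC=C(C)C | intermediate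
20 | diethylboron chelate of 19 | CC[C@H](CO[Si](c1ccccc1)(c1ccccc1)C(C)(C)C)[C@H]1CC(=[O+][B-](CC)(CC)O1)[C@H](C)CC[C@H](C)CCC=C(C)C | intermediate
21 | (3R,4R,6S,7R,10R)-3-({[tert-butyl(diphenyl)silyl]oxy}methyl)-7,10,14-trimethylpentadec-13-ene-4,6-diol | CC[C@H](CO[Si](c1ccccc1)(c1ccccc1)C(C)(C)C)[C@H](O)C[C@H](O)[C@H](C)CC[C@H](C)CCC=C(C)C | intermediate
22 | tert-butyl{(2R)-2-[(4R,6S)-6-[(2R,5R)-5,9-dimethyldec-8-en-2-yl]-2,2-dimethyl-1,3-dioxan-4-yl]butoxy}diphenylsilane | CC[C@H](CO[Si](c1ccccc1)(c1ccccc1)C(C)(C)C)[C@H]1C[C@H](OC(C)(C)O1)[C@H](C)CC[C@H](C)CCC=C(C)C | intermediate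
23 | (4S,7R)-7-[(4S,6R)-6-{(2R)-1-[tert-butyl(diphenyl)silyl]oxybutan-2-yl}-2,2-dimethyl-1,3-dioxan-4-yl]-4-methyloctanal | CC[C@H](CO[Si](c1ccccc1)(c1ccccc1)C(C)(C)C)[C@H]1C[C@H](OC(C)(C)O1)[C@H](C)CC[C@H](C)CCC=O | intermediate
24 | (4S,7R)-7-[(4S,6R)-6-{(2R)-1-[tert-butyl(diphenyl)silyl]oxybutan-2-yl}-2,2-dimethyl-1,3-dioxan-4-yl]-4-methyloctan-1-ol | CC[C@H](CO[Si](c1ccccc1)(c1ccccc1)C(C)(C)C)[C@H]1C[C@H](OC(C)(C)O1)[C@H](C)CC[C@H](C)CCCO | intermediate
25 | tert-butyl{(2R)-2-[(4R,6S)-6-[(2R,5S)-8-iodo-5-methyloctan-2-yl]-2,2-dimethyl-1,3-dioxan-4-yl]butoxy}diphenylsilane | CC[C@H](CO[Si](c1ccccc1)(c1ccccc1)C(C)(C)C)[C@H]1C[C@H](OC(C)(C)O1)[C@H](C)CC[C@H](C)CCCI | intermediate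
26 | (S)-but-3-yn-2-ol | C[C@H](O)C#C | starting material
27 | dilithio derivative of 26 (alkoxide–acetylide) | C[C@H](O[Li])C#C[Li] | intermediate
28 | (S)-hex-3-yn-2-ol | C[C@H](O)C#CCC | intermediate
29 | (2S,3Z)-hex-3-en-2-ol | C[C@H](O)/C=C\CC | intermediate
30 | (2S,3Z)-hex-3-en-2-yl propanoate | CCC(=O)O[C@@H](C)/C=C\CC | intermediate
31 | (E)-trimethylsilyl ketene acetal of 30 | C/C=C(\O[C@@H](C)/C=C\CC)O[Si](C)(C)C | intermediate
32 | trimethylsilyl (2R,3S,4E)-3-ethyl-2-methylhex-4-enoate | C[Si](C)(C)OC(=O)[C@H](C)[C@@H](CC)/C=C/C | intermediate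
33 | (2R,3S,4E)-3-ethyl-2-methylhex-4-enoic acid (major C2 epimer) | OC(=O)[C@H](C)[C@@H](CC)/C=C/C | intermediate
34 | (3R,4R,5R)-4-ethyl-3-methyl-5-[(1S)-1-(phenylselanyl)ethyl]oxolan-2-one | C[C@@H]1[C@@H](CC)[C@H]([C@H](C)[Se]c2ccccc2)OC1=O | intermediate
35 | selenoxide of 34 | C[C@@H]1[C@@H](CC)[C@H]([C@H](C)[Se](=O)c2ccccc2)OC1=O | intermediate
36 | (3R,4R,5S)-5-ethenyl-4-ethyl-3-methyloxolan-2-one (major isomer) | C[C@@H]1[C@@H](CC)[C@H](C=C)OC1=O | intermediate
37 | lithium enolate of 36 | CC1=C(O[Li])O[C@@H](C=C)[C@@H]1CC | intermediate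
38 | (3R,4R,5S)-5-ethenyl-4-ethyl-3-methyloxolan-2-one carrying the protected side chain at C3 (2′R,3′R,5′S,6′R,9′R; 1′-OTBDPS; 3′,5′-acetonide) | CC[C@H](CO[Si](c1ccccc1)(c1ccccc1)C(C)(C)C)[C@H]1C[C@H](OC(C)(C)O1)[C@H](C)CC[C@H](C)CCC[C@]2(C)[C@@H](CC)[C@H](C=C)OC2=O | intermediate
39 | 2-vinyl lactol from 38 (anomeric centre unassigned) | CC[C@H](CO[Si](c1ccccc1)(c1ccccc1)C(C)(C)C)[C@H]1C[C@H](OC(C)(C)O1)[C@H](C)CC[C@H](C)CCC[C@]2(C)[C@@H](CC)[C@H](C=C)OC2(O)C=C | intermediate
40 | γ-hydroxy divinyl ketone (C4 vinyl ketone, C1 allylic alcohol; C1 S, C5 R, C6 R) | CC[C@H](CO[Si](c1ccccc1)(c1ccccc1)C(C)(C)C)[C@H]1C[C@H](OC(C)(C)O1)[C@H](C)CC[C@H](C)CCC[C@@](C)(C(=O)C=C)[C@@H](CC)[C@@H](O)C=C | intermediate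
41 | 4-hydroxycyclohex-2-enone with C4 ketone and C1 carbinol (C1 S, C5 R, C6 R) | CC[C@H](CO[Si](c1ccccc1)(c1ccccc1)C(C)(C)C)[C@H]1C[C@H](OC(C)(C)O1)[C@H](C)CC[C@H](C)CCC[C@]2(C)[C@@H](CC)[C@@H](O)C=CC2=O | intermediate
42 | cyclohex-2-ene-1,4-diol (C1 S, C4 R, C5 R, C6 R) | CC[C@H](CO[Si](c1ccccc1)(c1ccccc1)C(C)(C)C)[C@H]1C[C@H](OC(C)(C)O1)[C@H](C)CC[C@H](C)CCC[C@]2(C)[C@@H](CC)[C@@H](O)C=C[C@@]2(C)O | intermediate
43 | protected target (1′-OTBDPS; 3′,5′-acetonide; ring 4R,5R,6R) | CC[C@H](CO[Si](c1ccccc1)(c1ccccc1)C(C)(C)C)[C@H]1C[C@H](OC(C)(C)O1)[C@H](C)CC[C@H](C)CCC[C@]2(C)[C@@H](CC)C(=O)C=C[C@@]2(C)O | intermediate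
44 | CNP0104178.2 | CC[C@H](CO)[C@H](O)C[C@H](O)[C@H](C)CC[C@H](C)CCC[C@]1(C)[C@@H](CC)C(=O)C=C[C@@]1(C)O | target

**Step count and risks**

Total: 27 steps. Longest linear sequence: 18 steps (1–6, 11–16, 22–27).

Most likely to fail:

Step 22 (quaternary alkylation of a hindered lactone enolate with an unactivated primary iodide). Fallback, setting out from 22 and 36 and coming back at 38: ozonolysis of 22 with Me2S work-up gives aldehyde 23 as an isolated compound. Its aldol addition to enolate 37 is fast even for this hindered enolate and again occurs anti to the β-ethyl group, giving the β-hydroxy lactone F1 (either C12′ carbinol epimer). 1,1′-Thiocarbonyldiimidazole with DMAP gives the imidazolylthiocarbonate F2. Barton–McCombie deoxygenation (Bu3SnH 1 M, AIBN, toluene, 90 °C, with the high hydride concentration meant to outrun cyclisation onto the vinyl group) then returns 38.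

Step 23 (single addition to a lactone carbonyl next to a quaternary carbon, and handling of the lactol/vinyl ketone). Fallback, setting out from 38 and coming back at 41 without a vinyl ketone or metathesis: MeLi (THF, −78 °C) adds once to give the methyl ketone F3 (ring–chain tautomer of its lactol). Ozonolysis of the vinyl group (O3, CH2Cl2, −78 °C; Me2S) gives the α-hydroxy aldehyde F4. Intramolecular aldol condensation (piperidinium acetate, toluene, 60 °C) can only go through the methyl group, because the other α-carbon is quaternary, and closes cyclohexenone 41.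

Step 25 (facial selectivity of the methyl addition; the conformational argument is the least secure point of the route). Fallback, setting out from 41 and coming back at 42, used if MeLi prefers the other face, because it delivers oxygen instead of carbon to the accessible face: Et3SiCl/imidazole gives the silyl ether F5. Wittig methylenation (Ph3P=CH2 from Ph3PCH3Br and KOt-Bu, toluene, 80 °C) gives the exocyclic diene F6. mCPBA (NaHCO3, CH2Cl2, −20 °C) epoxidises the more electron-rich 1,1-disubstituted alkene to the spiro-epoxide F7. LiEt3BH opens it at CH2 to the tertiary alcohol F8, and PPTS/MeOH removes the triethylsilyl group to give 42.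

Further compounds
F1 | step 22 | β-hydroxy lactone (aldol adduct of 37 and 23; C12′ carbinol) | CC[C@H](CO[Si](c1ccccc1)(c1ccccc1)C(C)(C)C)[C@H]1C[C@H](OC(C)(C)O1)[C@H](C)CC[C@H](C)CCC(O)[C@]2(C)[C@@H](CC)[C@H](C=C)OC2=O
F2 | step 22 | imidazolylthiocarbonate of F1 | CC[C@H](CO[Si](c1ccccc1)(c1ccccc1)C(C)(C)C)[C@H]1C[C@H](OC(C)(C)O1)[C@H](C)CC[C@H](C)CCC(OC(=S)n3ccnc3)[C@]2(C)[C@@H](CC)[C@H](C=C)OC2=O
F3 | step 23 | γ-hydroxy methyl ketone (C4 acetyl, C1 allylic alcohol) | CC[C@H](CO[Si](c1ccccc1)(c1ccccc1)C(C)(C)C)[C@H]1C[C@H](OC(C)(C)O1)[C@H](C)CC[C@H](C)CCC[C@@](C)(C(C)=O)[C@@H](CC)[C@@H](O)C=C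
F4 | step 23 | α-hydroxy aldehyde methyl ketone | CC[C@H](CO[Si](c1ccccc1)(c1ccccc1)C(C)(C)C)[C@H]1C[C@H](OC(C)(C)O1)[C@H](C)CC[C@H](C)CCC[C@@](C)(C(C)=O)[C@@H](CC)[C@@H](O)C=O
F5 | step 25 | C1 triethylsilyl ether of 41 | CC[C@H](CO[Si](c1ccccc1)(c1ccccc1)C(C)(C)C)[C@H]1C[C@H](OC(C)(C)O1)[C@H](C)CC[C@H](C)CCC[C@]2(C)[C@@H](CC)[C@@H](O[Si](CC)(CC)CC)C=CC2=O
F6 | step 25 | exocyclic C4 methylene diene | CC[C@H](CO[Si](c1ccccc1)(c1ccccc1)C(C)(C)C)[C@H]1C[C@H](OC(C)(C)O1)[C@H](C)CC[C@H](C)CCC[C@]2(C)[C@@H](CC)[C@@H](O[Si](CC)(CC)CC)C=CC2=C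
F7 | step 25 | C4 spiro-epoxide | CC[C@H](CO[Si](c1ccccc1)(c1ccccc1)C(C)(C)C)[C@H]1C[C@H](OC(C)(C)O1)[C@H](C)CC[C@H](C)CCC[C@]2(C)[C@@H](CC)[C@@H](O[Si](CC)(CC)CC)C=C[C@]23CO3
F8 | step 25 | C1 triethylsilyl ether of 42 | CC[C@H](CO[Si](c1ccccc1)(c1ccccc1)C(C)(C)C)[C@H]1C[C@H](OC(C)(C)O1)[C@H](C)CC[C@H](C)CCC[C@]2(C)[C@@H](CC)[C@@H](O[Si](CC)(CC)CC)C=C[C@@]2(C)O
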